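**Retrosynthetic overview**
1. The target poses two problems: the base-labile benzylic stereocentre C2 in ring C, and placing the prenyl group at C8 rather than C6 of the phloroglucinol ring A.
2. Key cut, C2–C1′ (ring C to catechol ring B): the flat, achiral γ-pyrone ring C (O1–C2=C3–C4=O) of an 8-prenylchromone is taken out of conjugation by a ligand-controlled Rh-catalysed 1,4-arylation. This joins the two halves and sets C2 in the penultimate step, with no chalcone and no oxa-Michael closure.
3. Second cut, C8–CH2: the prenyl group is loaded on O5 and relayed O5→C6→C8 by a Claisen–Cope double [3,3] shift through dearomatised ring-A dienones. C8 is the only position para to O5, and ring C already distinguishes O5 from O1.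
4. Ring order: ring A is bought (phloroacetophenone). Ring C is closed first by C1 insertion, where the two ortho OH groups are equivalent. Ring B is bought (4-bromocatechol) and attached last.
5. After C2 is set, only one mild acidic step follows, so the base-induced ring opening to the chalcone is never offered.

Key step: step 7

Assumption: the target SMILES is read as (2S). The sense of induction in step 7 is taken from the model for (S)-biaryl bisphosphine/Rh catalysts with cyclic enones, and the ligand antipode would serve if the sense proved opposite.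

**Step 1**
Reactants: 1 2′,4′,6′-trihydroxyacetophenone
Product: 3 5,7-dihydroxy-4H-chromen-4-one, via 4-ethoxybenzopyrylium perchlorate 2 (not isolated)
Conditions: HC(OEt)3 (excess), 70% aq HClO4 (1.1 equiv), 0 °C to rt; the moist salt is taken up directly in H2O, 90 °C
Reagents that add atoms: triethyl orthoformate, CCOC(OCC)OCC; water, O
Why: Acid-mediated orthoformate cyclocondensation of an o-hydroxyacetophenone (C-formylation of the enol ether by the diethoxycarbenium ion, closure through an ortho OH to the benzopyrylium salt, then hydrolysis) closes ring C, and only one chromone can form because the two ortho OH groups of 1 are equivalent.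

**Step 2**
Reactants: 3 5,7-dihydroxy-4H-chromen-4-one
Product: 4 5-hydroxy-7-(methoxymethoxy)-4H-chromen-4-one
Conditions: MOMCl (1.05 equiv), K2CO3 (1.1 equiv), acetone, 0 °C to rt
Reagents that add atoms: chloromethyl methyl ether (MOMCl), COCCl
Why: Williamson-type O-alkylation should be selective for 7-OH, the vinylogous-acid hydroxyl that is deprotonated first, while 5-OH is held in the hydrogen bond to C4=O.

**Step 3**
Reactants: 4 5-hydroxy-7-(methoxymethoxy)-4H-chromen-4-one; 5 prenyl bromide (1-bromo-3-methylbut-2-ene)
Product: 6 7-(methoxymethoxy)-5-(3-methylbut-2-enyloxy)-4H-chromen-4-one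
Conditions: K2CO3 (2 equiv), acetone, reflux
Reagents that add atoms: none
Why: Williamson etherification of the remaining chelated phenol with a reactive primary allylic bromide (SN2) should give the linear O5-prenyl ether, and amine-free acetone spares the base-sensitive C2 of the chromone.

**Step 4**
Reactants: 6 7-(methoxymethoxy)-5-(3-methylbut-2-enyloxy)-4H-chromen-4-one
Product: 9 5-hydroxy-7-(methoxymethoxy)-8-(3-methylbut-2-enyl)-4H-chromen-4-one, via C6 ortho-dienone 7 (not isolated), via C8 para-dienone 8 (not isolated)
Conditions: Eu(fod)3 (10 mol %), NaHCO3 (solid buffer), PhCl, 85 °C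
Reagents that add atoms: none
Why: In this Lewis-acid-catalysed aromatic para-Claisen (Claisen–Cope) rearrangement, known for 5-prenyloxy flavonoids, Eu(III) chelated between C4=O and O5 triggers the first [3,3] shift to C6, and the crowded 1,1-dimethylallyl dienone passes the group by a second [3,3] shift to C8 (para to O5) before tautomerisation restores ring A with the prenyl group in its linear form.

**Step 5**
Reactants: 10 4-bromocatechol
Product: 11 4-bromo-1,2-bis(methoxymethoxy)benzene
Conditions: MOMCl (2.4 equiv), K2CO3 (3 equiv), acetone, 0 to 40 °C, N2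
Reagents that add atoms: chloromethyl methyl ether (MOMCl), COCCl
Why: Double Williamson-type acetal formation masks the catechol with groups that tolerate organolithium and aqueous Rh chemistry and that leave together with the 7-O-MOM group at the end.

**Step 6**
Reactants: 11 4-bromo-1,2-bis(methoxymethoxy)benzene
Product: 14 [3,4-bis(methoxymethoxy)phenyl]boronic acid, via aryllithium 12 (not isolated), via lithium aryltriisopropoxyborate 13 (not isolated)
Conditions: n-BuLi (1.05 equiv), THF, –78 °C; B(OiPr)3 (1.3 equiv), –78 °C to rt; 1 M aq HCl to pH 5, 0 °C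
Reagents that add atoms: triisopropyl borate, CC(C)OB(OC(C)C)OC(C)C; water, O
Why: Bromine–lithium exchange is faster at –78 °C than MOM-directed ortho-lithiation, and trapping with the borate followed by cold, weakly acidic hydrolysis should give the boronic acid with both acetals intact.

**Step 7**
Reactants: 9 5-hydroxy-7-(methoxymethoxy)-8-(3-methylbut-2-enyl)-4H-chromen-4-one; 14 [3,4-bis(methoxymethoxy)phenyl]boronic acid
Product: 15 (2S)-2-[3,4-bis(methoxymethoxy)phenyl]-5-hydroxy-7-(methoxymethoxy)-8-(3-methylbut-2-enyl)-2,3-dihydro-4H-chromen-4-one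
Conditions: 14 (2.5 equiv), [RhCl(C2H4)2]2 (1.5 mol %), (S)-MeO-F12-BIPHEP [(S)-2,2′-bis{bis(3,4,5-trifluorophenyl)phosphino}-6,6′-dimethoxybiphenyl] (3.3 mol %), aq KOH (10 mol %), toluene/H2O 10:1, 25–40 °C, Ar
Reagents that add atoms: none
Why: This is the Rh(I)-catalysed asymmetric 1,4-addition of an arylboronic acid (Hayashi–Miyaura reaction), a reaction type established for 4H-chromen-4-ones: boron-to-rhodium transmetalation gives an aryl–Rh species, C2=C3 of the γ-pyrone inserts with aryl transfer to C2, and water protonates the oxa-π-allyl rhodium enolate at C3 and returns Rh–OH. No ring is closed: ring C is already in place and is only taken out of conjugation, so one operation forms the C2–C1′ bond, joins the A/C half to ring B and turns a flat achiral benzopyrone into the C2-stereogenic chromanone. C2, the only stereocentre, is controlled by the ligand alone; by the quadrant model for (S)-biaryl bisphosphines and cyclic enones the aryl group should be delivered to the Re face of C2, which corresponds to (S). Chemoselectivity for C2=C3 over the prenyl C=C is secured by the substrate, since aryl–Rh(I) inserts into the carbonyl-polarised alkene and not into an isolated trisubstituted one, and the 1,4-mode is favoured over attack at C4 in toluene. The chelated 5-OH···O=C4 hydrogen bond raises the acceptor strength of the otherwise electron-rich 5,7-dioxygenated chromone, and it stays protonated because only catalytic base is present. The electron-poor ligand allows a low temperature, at which protonolysis of the enolate should outrun both β-elimination of the C8a phenoxide (opening to the chalcone, the racemisation channel) and 1,2-addition to the product ketone.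

**Step 8**
Reactants: 15 (2S)-2-[3,4-bis(methoxymethoxy)phenyl]-5-hydroxy-7-(methoxymethoxy)-8-(3-methylbut-2-enyl)-2,3-dihydro-4H-chromen-4-one
Product: 16 (2S)-2-(3,4-dihydroxyphenyl)-5,7-dihydroxy-8-(3-methylbut-2-enyl)-2,3-dihydro-4H-chromen-4-one (target)
Conditions: HCl (1.25 M in MeOH), 40 °C, Ar, short contact time; aq NaHCO3 to pH 6, extraction
Reagents that add atoms: none
Why: Acid-catalysed acetal methanolysis removes all three MOM groups without touching C2, because flavanones with free 4′-OH and 5-OH racemise through base-induced ring opening and not under mild acid, and the moderate temperature should keep the freed 7-OH from adding to the prenyl alkene.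

**Compound list**
1 | 2′,4′,6′-trihydroxyacetophenone | CC(=O)c1c(O)cc(O)cc1O | starting material
2 | 4-ethoxy-5,7-dihydroxychromenylium perchlorate | CCOc1cc[o+]c2cc(O)cc(O)c12.[O-]Cl(=O)(=O)=O | intermediate
3 | 5,7-dihydroxy-4H-chromen-4-one | O=C1C=COc2cc(O)cc(O)c12 | intermediate
4 | 5-hydroxy-7-(methoxymethoxy)-4H-chromen-4-one | O=C1C=COc2cc(OCOC)cc(O)c12 | intermediate
5 | prenyl bromide (1-bromo-3-methylbut-2-ene) | CC(C)=CCBr | starting material
6 | 7-(methoxymethoxy)-5-(3-methylbut-2-enyloxy)-4H-chromen-4-one | O=C1C=COc2cc(OCOC)cc(OCC=C(C)C)c12 | intermediate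
7 | 7-(methoxymethoxy)-6-(2-methylbut-3-en-2-yl)-4H-chromene-4,5(6H)-dione (racemic, transient) | O=C1C=COC2=C1C(=O)C(C(C)(C)C=C)C(OCOC)=C2 | intermediate
8 | 7-(methoxymethoxy)-8-(3-methylbut-2-enyl)-4H-chromene-4,5(8H)-dione (racemic, transient) | O=C1C=COC2=C1C(=O)C=C(OCOC)C2CC=C(C)C | intermediate
9 | 5-hydroxy-7-(methoxymethoxy)-8-(3-methylbut-2-enyl)-4H-chromen-4-one | O=C1C=COc2c(CC=C(C)C)c(OCOC)cc(O)c12 | intermediate
10 | 4-bromocatechol | Oc1ccc(Br)cc1O | starting material
11 | 4-bromo-1,2-bis(methoxymethoxy)benzene | COCOc1ccc(Br)cc1OCOC | intermediate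
12 | [3,4-bis(methoxymethoxy)phenyl]lithium | [Li]c1ccc(OCOC)c(OCOC)c1 | intermediate
13 | lithium [3,4-bis(methoxymethoxy)phenyl]triisopropoxyborate | [Li+].CC(C)O[B-](OC(C)C)(OC(C)C)c1ccc(OCOC)c(OCOC)c1 | intermediate
14 | [3,4-bis(methoxymethoxy)phenyl]boronic acid | OB(O)c1ccc(OCOC)c(OCOC)c1 | intermediate
15 | (2S)-2-[3,4-bis(methoxymethoxy)phenyl]-5-hydroxy-7-(methoxymethoxy)-8-(3-methylbut-2-enyl)-2,3-dihydro-4H-chromen-4-one | CC(C)=CCc1c(OCOC)cc(O)c2c1O[C@H](c1ccc(OCOC)c(OCOC)c1)CC2=O | intermediate
16 | CNP0188247.1 | CC(C)=CCc1c(O)cc(O)c2c1O[C@H](c1ccc(O)c(O)c1)CC2=O | target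

**Total step count:** 8.
**Longest linear sequence:** 6 (steps 1, 2, 3, 4, 7, 8).

**Steps most likely to fail**

**Step 7.**
- Risk: insertion of the electron-rich chromone into aryl–Rh may be slower than protodeboronation of the electron-rich boronic acid. β-Elimination of the phenoxide from the rhodium enolate, followed by unselective re-closure, may also erode the enantiomeric purity.
- Fallback: bond formation and stereocontrol are separated. It sets out from 9 and 14 and comes back at 15.
- A cationic Pd(II)/2,2′-bipyridine catalyst in aqueous medium performs the conjugate arylation without a chiral ligand. This gives racemic 2-[3,4-bis(methoxymethoxy)phenyl]-5-hydroxy-7-(methoxymethoxy)-8-(3-methylbut-2-enyl)chroman-4-one F1.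
- F1 is then submitted to kinetic resolution by asymmetric transfer hydrogenation (Noyori–Ikariya type Cp*Rh(III)/(R,R)-TsDPEN, HCO2H/Et3N, EtOAc, rt), which is known for flavanones.
- The (2R)-ketone should be reduced to the cis-(2R,4R)-flavan-4-ol F2, which is removed by chromatography. The unreacted (2S)-ketone is 15.

**Step 4.**
- Risk: the first dienone may tautomerise before the Cope shift, which arrests the allyl group at C6 in its inverted form. The Lewis acid may also ionise the allylic C–O bond with loss of the prenyl group.
- Fallback: the C8–C bond is made by cross-coupling instead of rearrangement. It sets out from 4 and comes back at 9.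
- 4 is alkylated at O5 (MOMCl, NaH, THF) to 5,7-bis(methoxymethoxy)-4H-chromen-4-one F3.
- Electrophilic iodination (NIS, DMF, rt) goes to C8 in 5-O-alkylated 5,7-dioxygenated benzopyrones and gives 8-iodo-5,7-bis(methoxymethoxy)-4H-chromen-4-one F4.
- Stille coupling with tributyl(3-methylbut-2-enyl)stannane (Pd(PPh3)4, DMF, 80 °C) gives 5,7-bis(methoxymethoxy)-8-(3-methylbut-2-enyl)-4H-chromen-4-one F5.
- Brief methanolysis with catalytic p-TsOH at 0 °C removes only the carbonyl-assisted peri 5-O-MOM group and gives 9.

**Step 8.**
- Risk: the freed 7-OH may add to the protonated prenyl alkene (chroman formation), the alkene may take up solvent, or the catechol may be oxidised by air during the acid treatment.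
- Fallback: acid is removed from the endgame by carrying fluoride-labile silyl ethers. It sets out from 3 and 10 and comes back at 16.
- 3 is silylated at O7 (TIPSCl, imidazole, DMF) to 5-hydroxy-7-(triisopropylsilyloxy)-4H-chromen-4-one F6.
- F6 is etherified at O5 under neutral Mitsunobu conditions (3-methylbut-2-en-1-ol, PPh3, DIAD) to 5-(3-methylbut-2-enyloxy)-7-(triisopropylsilyloxy)-4H-chromen-4-one F7.
- F7 is rearranged as in step 4 to 5-hydroxy-8-(3-methylbut-2-enyl)-7-(triisopropylsilyloxy)-4H-chromen-4-one F8.
- In parallel, 10 gives 4-bromo-1,2-bis(tert-butyldimethylsilyloxy)benzene F9 with TBSCl/imidazole. Bromine–lithium exchange and borylation as in step 6 then give [3,4-bis(tert-butyldimethylsilyloxy)phenyl]boronic acid F10.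
- The arylation of step 7 joins F8 and F10 to the (2S)-tris-silyl flavanone F11.
- Et3N·3HF in THF at 0 °C to rt then frees the three phenols at a weakly acidic, non-ionising pH to give 16.

**Further compounds**
F1 | step 7 | racemic 2-[3,4-bis(methoxymethoxy)phenyl]-5-hydroxy-7-(methoxymethoxy)-8-(3-methylbut-2-enyl)chroman-4-one | CC(C)=CCc1c(OCOC)cc(O)c2c1OC(c1ccc(OCOC)c(OCOC)c1)CC2=O
F2 | step 7 | (2R,4R)-2-[3,4-bis(methoxymethoxy)phenyl]-7-(methoxymethoxy)-8-(3-methylbut-2-enyl)chromane-4,5-diol (cis-flavan-4-ol) | CC(C)=CCc1c(OCOC)cc(O)c2c1O[C@@H](c1ccc(OCOC)c(OCOC)c1)C[C@H]2O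
F3 | step 4 | 5,7-bis(methoxymethoxy)-4H-chromen-4-one | O=C1C=COc2cc(OCOC)cc(OCOC)c12
F4 | step 4 | 8-iodo-5,7-bis(methoxymethoxy)-4H-chromen-4-one | O=C1C=COc2c(I)c(OCOC)cc(OCOC)c12
F5 | step 4 | 5,7-bis(methoxymethoxy)-8-(3-methylbut-2-enyl)-4H-chromen-4-one | O=C1C=COc2c(CC=C(C)C)c(OCOC)cc(OCOC)c12
F6 | step 8 | 5-hydroxy-7-(triisopropylsilyloxy)-4H-chromen-4-one | O=C1C=COc2cc(O[Si](C(C)C)(C(C)C)C(C)C)cc(O)c12
F7 | step 8 | 5-(3-methylbut-2-enyloxy)-7-(triisopropylsilyloxy)-4H-chromen-4-one | O=C1C=COc2cc(O[Si](C(C)C)(C(C)C)C(C)C)cc(OCC=C(C)C)c12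
F8 | step 8 | 5-hydroxy-8-(3-methylbut-2-enyl)-7-(triisopropylsilyloxy)-4H-chromen-4-one | O=C1C=COc2c(CC=C(C)C)c(O[Si](C(C)C)(C(C)C)C(C)C)cc(O)c12
F9 | step 8 | 4-bromo-1,2-bis(tert-butyldimethylsilyloxy)benzene | Brc1ccc(O[Si](C)(C)C(C)(C)C)c(O[Si](C)(C)C(C)(C)C)c1
F10 | step 8 | [3,4-bis(tert-butyldimethylsilyloxy)phenyl]boronic acid | OB(O)c1ccc(O[Si](C)(C)C(C)(C)C)c(O[Si](C)(C)C(C)(C)C)c1
F11 | step 8 | (2S)-2-[3,4-bis(tert-butyldimethylsilyloxy)phenyl]-5-hydroxy-8-(3-methylbut-2-enyl)-7-(triisopropylsilyloxy)-2,3-dihydro-4H-chromen-4-one | CC(C)=CCc1c(O[Si](C(C)C)(C(C)C)C(C)C)cc(O)c2c1O[C@H](c1ccc(O[Si](C)(C)C(C)(C)C)c(O[Si](C)(C)C(C)(C)C)c1)CC2=O
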